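**Retrosynthetic overview**

1. Target 19 ⇐ epoxy alcohol 18 (oxidation) ⇐ allylic alcohol 17 (hydroxyl-directed epoxidation places the oxirane on the angular-methyl face) ⇐ enone 13, after the side chain is finished by Shi epoxidation, epoxide-to-allylic-alcohol isomerisation and acetylation.
2. Enone 13 ⇐ linear dienone 11 by dissolving-metal 1,6-reduction (ring-fusion H enters anti to the angular methyl, giving the trans fusion).
3. Seven-membered ring ⇐ anion-accelerated divinylcyclopropane rearrangement of cyclopropyl methyl ketone 8 (sets the quaternary carbon).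
4. Cyclopentene and cyclopropane, with the ring CH and the tertiary carbinol stereocentres ⇐ one gold-catalysed enyne cyclisation / 1,5-acyloxy shift / cyclopropanation of acyclic ester 5 with isoprene.
5. 5 ⇐ nerylacetone + ethynylmagnesium bromide, resolved as the camphanate. Ring order: cyclopentene and cyclopropane together (step 3), cycloheptadienone (step 5), oxirane (step 11).

Assumption: in step 3 the migrating acyloxy group reaches the tertiary carbon on the same face as the new ring C–C bond (syn delivery), which is why the (5Z)-ketone 1 is used; this is a geometric argument, not a documented stereochemical result.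

Locants in names follow azulene numbering: C1 bears the side chain, C3a the angular methyl, C5 the ring oxygen function, C6 the ring methyl, C8a the ring-fusion hydrogen.

**Route**

Step 1
Reactants: 1 nerylacetone, (5Z)-6,10-dimethylundeca-5,9-dien-2-one; 2 ethynylmagnesium bromide
Product: 3 (6Z)-3,7,11-trimethyldodeca-6,10-dien-1-yn-3-ol (racemic)
Conditions: HC≡CMgBr (1.3 equiv), THF, 0 °C to 23 °C; aq. NH4Cl
Reagents that add atoms: ethynylmagnesium bromide (2), C#C[Mg]Br
Why: Grignard 1,2-addition to the methyl ketone gives the tertiary propargylic alcohol without touching the (Z)-alkene; the new centre is racemic and is resolved in step 2.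

Step 2
Reactants: 3 racemic propargylic alcohol; 4 (1S)-(−)-camphanic chloride
Product: 5 (3R,6Z)-3,7,11-trimethyldodeca-6,10-dien-1-yn-3-yl (1S,4R)-camphanate (single diastereomer)
Conditions: 4 (1.2 equiv), Et3N, DMAP (0.2 equiv), CH2Cl2, 23 °C; separation of the two diastereomeric esters on silica gel
Reagents that add atoms: (1S)-(−)-camphanic chloride (4), CC1(C)[C@@]2(C)CC[C@]1(C(=O)Cl)OC2=O
Why: DMAP-catalysed acylation gives two diastereomeric camphanates (classical resolution through diastereomeric esters), the (3S)-ester is removed, and the enolisation-proof camphanoyl group serves as the migrating acyl group in step 3.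

Step 3
Reactants: 5 (3R)-camphanate; 6 isoprene
Product: 7 (2S)-6-methyl-2-{(1S)-3-methyl-2-[(1R,2R)-2-methyl-2-vinylcyclopropyl]cyclopent-2-en-1-yl}hept-5-en-2-yl (1S,4R)-camphanate (vinyl cis to the cyclopentenyl group)
Conditions: [Au(NCMe){P(t-Bu)2(biphenyl-2-yl)}]SbF6 (3 mol %), isoprene (20 equiv), CH2Cl2, −30 °C to 0 °C
Reagents that add atoms: isoprene (6), C=CC(C)=C
Why: Gold-catalysed 1,6-enyne 5-exo-dig cyclisation with 1,5-acyloxy migration and intermolecular cyclopropanation forms the cyclopentene and the cyclopropane in one operation: the acyloxy group can only bridge to the former alkene carbon if it is cis to it, so the (3R) centre fixes the ring CH as (S), syn delivery across the (Z)-alkene sets the tertiary ester carbon as (S), and the resulting alkenyl gold carbene cyclopropanates the more nucleophilic 1,1-disubstituted bond of isoprene cis-selectively, anti to the bulky ring substituent.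

Step 4
Reactants: 7 vinylcyclopropane
Product: 8 (2S)-2-{(1S)-2-[(1S,2S)-2-acetyl-2-methylcyclopropyl]-3-methylcyclopent-2-en-1-yl}-6-methylhept-5-en-2-yl (1S,4R)-camphanate (acetyl cis to the cyclopentenyl group)
Conditions: PdCl2 (10 mol %), CuCl (1 equiv), O2 (1 atm), DMF/H2O (7:1), 23 °C
Reagents that add atoms: water, O
Why: Wacker–Tsuji oxidation converts only the monosubstituted vinyl group into a methyl ketone (Markovnikov hydroxypalladation at the cyclopropyl-stabilised carbon) and leaves the tri- and tetrasubstituted alkenes and all stereocentres untouched.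

Step 5
Reactants: 8 cyclopropyl methyl ketone
Product: 11 (1S,3aR)-1-[(2S)-2-(camphanoyloxy)-6-methylhept-5-en-2-yl]-3a,6-dimethyl-2,3,3a,4-tetrahydroazulen-5(1H)-one, via lithium enolate 9 (not isolated), via ring lithium dienolate 10 (not isolated)
Conditions: LiN(SiMe3)2 (1.1 equiv), THF, −78 °C to 45 °C; then PhS(Cl)=N-t-Bu (1.3 equiv), −78 °C to 0 °C
Reagents that add atoms: none
Why: The only enolisable position gives the 2-oxidovinyl cyclopropane, whose anion-accelerated cis-divinylcyclopropane (Cope) rearrangement closes the seven-membered ring and creates the quaternary carbon with the new CH2 anti to the side chain (methyl cis to it), and the regiodefined ring enolate is then dehydrogenated in the same flask (Mukaiyama sulfinimidoyl chloride oxidation) to the linear dienone.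

Step 6
Reactants: 11 dienone camphanate
Product: 13 (1S,3aR,8aS)-1-[(2S)-2-hydroxy-6-methylhept-5-en-2-yl]-3a,6-dimethyl-2,3,3a,4,8,8a-hexahydroazulen-5(1H)-one, via β,γ-unsaturated ketone 12 (not isolated)
Conditions: Li (10 equiv), NH3(l)/THF, t-BuOH (1 equiv), −78 °C; NH4Cl; then DBU (0.2 equiv), CH2Cl2, 23 °C
Reagents that add atoms: none
Why: Birch-type 1,6-reduction of the linear dienone protonates the ring-fusion carbon from the face opposite the angular methyl and the side chain (trans fusion); the isolated side-chain alkene is inert, excess lithium cleaves the hindered camphanate by acyl–oxygen fission, and DBU moves the double bond back into conjugation.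

Step 7
Reactants: 13 enone alcohol
Product: 14 (1S,3aR,8aS)-1-{(2S)-4-[(2S)-3,3-dimethyloxiran-2-yl]-2-hydroxybutan-2-yl}-3a,6-dimethyl-2,3,3a,4,8,8a-hexahydroazulen-5(1H)-one
Conditions: ent-Shi ketone (L-fructose-derived, 30 mol %), Oxone (2KHSO5·KHSO4·K2SO4), K2CO3, Bu4NHSO4, MeCN/CH2(OMe)2/aq. buffer pH 10.5, 0 °C
Reagents that add atoms: Oxone (potassium peroxymonosulfate), [K+].OOS(=O)(=O)[O-]
Why: Shi asymmetric epoxidation attacks only the electron-rich trisubstituted side-chain alkene (the enone is deactivated), and the enantiomeric ketone catalyst gives the (S)-oxirane by reagent control.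

Step 8
Reactants: 14 epoxy enone
Product: 15 (1S,3aR,8aS)-1-[(2S,5S)-2,5-dihydroxy-6-methylhept-6-en-2-yl]-3a,6-dimethyl-2,3,3a,4,8,8a-hexahydroazulen-5(1H)-one
Conditions: Cp2TiCl2 (2.5 equiv), Mn (8 equiv), THF, 23 °C (pre-formed Cp2TiCl added to 14); then 1 M HCl
Reagents that add atoms: none
Why: Titanocene-mediated radical opening of the trisubstituted epoxide (Nugent–RajanBabu type) gives the tertiary radical, which loses a methyl hydrogen to a second equivalent of the trivalent titanium reagent to form the isopropenyl carbinol, with the C–O stereocentre untouched.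

Step 9
Reactants: 15 diol
Product: 16 (2S,5S)-5-acetoxy side-chain enone, (1S,3aR,8aS)-1-[(2S,5S)-5-acetoxy-2-hydroxy-6-methylhept-6-en-2-yl]-3a,6-dimethyl-2,3,3a,4,8,8a-hexahydroazulen-5(1H)-one
Conditions: Ac2O (1.5 equiv), pyridine, DMAP (5 mol %), CH2Cl2, 0 °C
Reagents that add atoms: acetic anhydride, CC(=O)OC(C)=O
Why: Standard acylation acetylates the secondary allylic alcohol selectively; the hindered tertiary alcohol does not react under these conditions.

Step 10
Reactants: 16 acetoxy enone
Product: 17 (1S,3aR,5R,8aS)-1-[(2S,5S)-5-acetoxy-2-hydroxy-6-methylhept-6-en-2-yl]-3a,6-dimethyl-1,2,3,3a,4,5,8,8a-octahydroazulen-5-ol (5-OH cis to the angular methyl)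
Conditions: NaBH4, CeCl3·7H2O, MeOH, −78 °C
Reagents that add atoms: none
Why: Luche 1,2-reduction spares the acetate, and hydride attacks from the face opposite the pseudo-axial angular methyl (1,3 to the carbonyl), giving the alcohol cis to that methyl.

Step 11
Reactants: 17 allylic alcohol
Product: 18 6,7-epoxide of 17 with the oxirane cis to the 5-hydroxyl and the angular methyl
Conditions: VO(acac)2 (5 mol %), t-BuOOH (1.5 equiv), CH2Cl2, 0 °C to 23 °C
Reagents that add atoms: tert-butyl hydroperoxide, CC(C)(C)OO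
Why: Vanadium-catalysed hydroxyl-directed epoxidation delivers oxygen syn to the ring hydroxyl, setting both oxirane stereocentres on the methyl face, while the isopropenyl group, which has no free allylic hydroxyl, is left alone.

Step 12
Reactants: 18 epoxy alcohol
Product: 19 target epoxy ketone CNP0165281.1
Conditions: Dess–Martin periodinane (1.5 equiv), NaHCO3, CH2Cl2, 0 °C to 23 °C
Reagents that add atoms: none
Why: Dess–Martin oxidation converts the secondary epoxy alcohol into the α,β-epoxy ketone under buffered, non-epimerising conditions; the tertiary alcohol, acetate and alkene are unaffected.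

**Compound list**

1 | nerylacetone, (5Z)-6,10-dimethylundeca-5,9-dien-2-one | CC(=O)CC/C=C(C)\CCC=C(C)C | starting material
2 | ethynylmagnesium bromide | C#C[Mg]Br | starting material
3 | (6Z)-3,7,11-trimethyldodeca-6,10-dien-1-yn-3-ol, racemic | C#CC(C)(O)CC/C=C(C)\CCC=C(C)C | intermediate
4 | (1S)-(−)-camphanic chloride, (1S,4R)-4,7,7-trimethyl-3-oxo-2-oxabicyclo[2.2.1]heptane-1-carbonyl chloride | CC1(C)[C@@]2(C)CC[C@]1(C(=O)Cl)OC2=O | starting material
5 | (3R,6Z)-3,7,11-trimethyldodeca-6,10-dien-1-yn-3-yl (1S,4R)-camphanate | C#C[C@](C)(OC(=O)[C@]1(OC2=O)CC[C@]2(C)C1(C)C)CC/C=C(C)\CCC=C(C)C | intermediate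
6 | isoprene | C=CC(C)=C | starting material
7 | cyclopentenyl vinylcyclopropane camphanate (product of step 3; vinyl cis to cyclopentenyl) | C=C[C@@]1(C)C[C@H]1C2=C(C)CC[C@@H]2[C@@](C)(OC(=O)[C@]3(OC4=O)CC[C@]4(C)C3(C)C)CCC=C(C)C | intermediate
8 | cyclopentenyl acetylcyclopropane camphanate (acetyl cis to cyclopentenyl) | CC(=O)[C@@]1(C)C[C@H]1C2=C(C)CC[C@@H]2[C@@](C)(OC(=O)[C@]3(OC4=O)CC[C@]4(C)C3(C)C)CCC=C(C)C | intermediate
9 | lithium enolate of 8 (1-oxidovinyl cyclopropane) | [Li]OC(=C)[C@@]1(C)C[C@H]1C2=C(C)CC[C@@H]2[C@@](C)(OC(=O)[C@]3(OC4=O)CC[C@]4(C)C3(C)C)CCC=C(C)C | intermediate (not isolated)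
10 | lithium (1S,3aR)-1-[(2S)-2-(camphanoyloxy)-6-methylhept-5-en-2-yl]-3a,6-dimethyl-1,2,3,3a,4,7-hexahydroazulen-5-olate | [Li]OC1=C(C)CC=C2[C@@H]([C@@](C)(OC(=O)[C@]3(OC4=O)CC[C@]4(C)C3(C)C)CCC=C(C)C)CC[C@]2(C)C1 | intermediate (not isolated)
11 | (1S,3aR)-1-[(2S)-2-(camphanoyloxy)-6-methylhept-5-en-2-yl]-3a,6-dimethyl-2,3,3a,4-tetrahydroazulen-5(1H)-one | CC1=CC=C2[C@@H]([C@@](C)(OC(=O)[C@]3(OC4=O)CC[C@]4(C)C3(C)C)CCC=C(C)C)CC[C@]2(C)CC1=O | intermediate
12 | (1S,3aR,8aS)-1-[(2S)-2-hydroxy-6-methylhept-5-en-2-yl]-3a,6-dimethyl-2,3,3a,4,6,8a-hexahydroazulen-5(1H)-one (C6 epimers) | CC(C)=CCC[C@](C)(O)[C@H]1CC[C@]2(C)CC(=O)C(C)C=C[C@@H]12 | intermediate (not isolated)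
13 | (1S,3aR,8aS)-1-[(2S)-2-hydroxy-6-methylhept-5-en-2-yl]-3a,6-dimethyl-2,3,3a,4,8,8a-hexahydroazulen-5(1H)-one | CC(C)=CCC[C@](C)(O)[C@H]1CC[C@]2(C)CC(=O)C(C)=CC[C@@H]12 | intermediate
14 | side-chain (S)-epoxide of 13 | CC1(C)O[C@H]1CC[C@](C)(O)[C@H]2CC[C@]3(C)CC(=O)C(C)=CC[C@@H]23 | intermediate
15 | (1S,3aR,8aS)-1-[(2S,5S)-2,5-dihydroxy-6-methylhept-6-en-2-yl]-3a,6-dimethyl-2,3,3a,4,8,8a-hexahydroazulen-5(1H)-one | C=C(C)[C@@H](O)CC[C@](C)(O)[C@H]1CC[C@]2(C)CC(=O)C(C)=CC[C@@H]12 | intermediate
16 | (1S,3aR,8aS)-1-[(2S,5S)-5-acetoxy-2-hydroxy-6-methylhept-6-en-2-yl]-3a,6-dimethyl-2,3,3a,4,8,8a-hexahydroazulen-5(1H)-one | C=C(C)[C@@H](OC(C)=O)CC[C@](C)(O)[C@H]1CC[C@]2(C)CC(=O)C(C)=CC[C@@H]12 | intermediate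
17 | (5R)-allylic alcohol from 16 (5-OH cis to the angular methyl) | C=C(C)[C@@H](OC(C)=O)CC[C@](C)(O)[C@H]1CC[C@]2(C)C[C@@H](O)C(C)=CC[C@@H]12 | intermediate
18 | 6,7-epoxy alcohol (oxirane cis to 5-OH and to the angular methyl) | C=C(C)[C@@H](OC(C)=O)CC[C@](C)(O)[C@H]1CC[C@]2(C)C[C@@H](O)[C@@]3(C)O[C@H]3C[C@@H]12 | intermediate
19 | CNP0165281.1 | C=C(C)[C@H](CC[C@](C)(O)[C@H]1CC[C@]2(C)CC(=O)[C@@]3(C)O[C@H]3C[C@@H]12)OC(C)=O | target

**Totals and risk**

Total step count: 12. Longest linear sequence: 12 steps (from 1).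

Three steps most likely to fail:

Step 3 (key cascade). The syn delivery of the acyloxy group, the choice of the substituted double bond of isoprene, and the cis geometry and facial sense of the cyclopropanation all have to hold. Fallback: starting again from 5, the same gold cascade is run with 3-methylbut-3-en-2-yl acetate as the trapping alkene. This alkene has only one double bond and carries the future acetyl carbon as a protected carbinol, giving the 1-acetoxyethyl cyclopropane F6. K2CO3 in MeOH removes the secondary acetate (the hindered camphanate stays) to give the secondary alcohol F7, and Dess–Martin oxidation brings the material back to 8, bypassing 7 and the Wacker step.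

Step 5 (enolate rearrangement and dehydrogenation). The lithium enolate only rearranges if the cyclopropane is cis, and the hindered enolate may resist the sulfinimidoyl chloride. Fallback: starting from 8, LDA/t-BuMe2SiCl gives the silyl enol ether F8. Thermolysis in toluene at 110 °C (up to 180 °C in o-dichlorobenzene, where a trans cyclopropane equilibrates to cis through reversible ring opening) gives the ring silyl enol ether F9. DDQ with 2,6-lutidine, by hydride abstraction from the doubly allylic CH2, returns the route to 11.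

Step 2 (resolution). The two camphanates may not separate preparatively. Fallback: starting from 1, Horner–Wadsworth–Emmons olefination with triethyl phosphonoacetate/NaH gives ethyl (2E,6Z)-farnesoate F1 after removal of the minor 2Z ester. i-Bu2AlH gives (2E,6Z)-farnesol F2. Sharpless epoxidation with Ti(OiPr)4, D-(−)-diethyl tartrate and t-BuOOH gives the (2R,3R)-epoxy alcohol F3. CCl4/PPh3 gives the epoxy chloride F4, and n-BuLi (3 equiv) fragments it to the enantioenriched (3R)-propargylic alcohol F5. Acylation with 4 then gives 5 directly, with no separation needed.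

**Further compounds**

F1 | step 2 | ethyl (2E,6Z)-3,7,11-trimethyldodeca-2,6,10-trienoate | CCOC(=O)/C=C(\C)CC/C=C(C)\CCC=C(C)C
F2 | step 2 | (2E,6Z)-farnesol | OC/C=C(\C)CC/C=C(C)\CCC=C(C)C
F3 | step 2 | (2R,3R)-2,3-epoxy-(6Z)-farnesol | OC[C@H]1O[C@]1(C)CC/C=C(C)\CCC=C(C)C
F4 | step 2 | 1-chloro-2,3-epoxide corresponding to F3 | ClC[C@H]1O[C@]1(C)CC/C=C(C)\CCC=C(C)C
F5 | step 2 | (3R,6Z)-3,7,11-trimethyldodeca-6,10-dien-1-yn-3-ol | C#C[C@](C)(O)CC/C=C(C)\CCC=C(C)C
F6 | step 3 | cyclopentenyl (1-acetoxyethyl)cyclopropane camphanate (carbinol epimers) | CC(OC(C)=O)[C@@]1(C)C[C@H]1C2=C(C)CC[C@@H]2[C@@](C)(OC(=O)[C@]3(OC4=O)CC[C@]4(C)C3(C)C)CCC=C(C)C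
F7 | step 3 | cyclopentenyl (1-hydroxyethyl)cyclopropane camphanate (carbinol epimers) | CC(O)[C@@]1(C)C[C@H]1C2=C(C)CC[C@@H]2[C@@](C)(OC(=O)[C@]3(OC4=O)CC[C@]4(C)C3(C)C)CCC=C(C)C
F8 | step 5 | tert-butyldimethylsilyl enol ether of 8 | C=C(O[Si](C)(C)C(C)(C)C)[C@@]1(C)C[C@H]1C2=C(C)CC[C@@H]2[C@@](C)(OC(=O)[C@]3(OC4=O)CC[C@]4(C)C3(C)C)CCC=C(C)C
F9 | step 5 | ring tert-butyldimethylsilyl dienol ether (silyl analogue of 10) | CC(C)(C)[Si](C)(C)OC1=C(C)CC=C2[C@@H]([C@@](C)(OC(=O)[C@]3(OC4=O)CC[C@]4(C)C3(C)C)CCC=C(C)C)CC[C@]2(C)C1
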